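The north-west run leaves you a leftover. Its readings level off near 16.4% at 15.0 min, which is 0.0508 M of complex with two exchanged. That amount has taken twice its concentration in incoming ligand, out of the 0.21 M charged, so by that reading 0.108 M of the ligand is not in that product.

| setting | south-west | north-west | birch | alder |
|---|---|---|---|---|
| starting complex | 0.20 M | 0.31 M | 0.14 M | 0.14 M |
| incoming ligand | 0.21 M | 0.21 M | 0.210 M | 0.210 M |
| temperature | 20 °C | 32 °C | 40 °C | 25 °C |
| remark | run made earlier | run made earlier |  |  |
| time |  |  | 15 min | 15 min |

| run | time / min | complex with two exchanged / % |
|---|---|---|
| south-west | 2.00 | 2.5 |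
| south-west | 4.00 | 5.5 |
| south-west | 6.00 | 8.2 |
| south-west | 8.00 | 11.8 |
| south-west | 10.0 | 15.9 |
| south-west | 12.0 | 19.4 |
| south-west | 15.0 | 22.4 |
| north-west | 2.00 | 5.3 |
| north-west | 4.00 | 10.6 |
| north-west | 6.00 | 13.0 |
| north-west | 8.00 | 14.8 |
| north-west | 10.0 | 15.5 |
| north-west | 12.0 | 15.4 |
| north-west | 15.0 | 16.4 |

(standard deviation of a reading: 0.5 percentage points)

* the winner by amount of complex with two exchanged, in percent of the starting complex charged; "neither" if no more than 2 percentage points parts them (birch / alder / neither)
* how much complex with two exchanged is there at the end, in percent of the starting complex charged: birch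
* how much complex with two exchanged is there at the end, in percent of the starting complex charged: alder

- for leaving ligand the crystals are counted in
- as a solid, counted per litre of solution: crystals
- the analysis behind the earlier runs scatters by 0.5 percentage points, standard deviation
- reactions considered so far: complex with one exchanged -> decomposed reagent; crystals <-> leaving ligand; leaving ligand + starting complex -> side product; complex with one exchanged + incoming ligand -> leaving ligand + complex with two exchanged; starting complex + incoming ligand -> leaving ligand + complex with one exchanged

1. Take the main steps alone. Starting complex takes one incoming ligand, then a second, so each complex with two exchanged costs 2 ligands. In birch and alder, incoming ligand is therefore the limiting reagent, and with no losses it would carry 75.0% of the starting complex through.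

2. Add the losses. At the last reading of the north-west run, 48.4% of the ligand charged sits in complex with two exchanged. Call this the ligand share, twice the concentration of that product over the ligand charged. The remainder can stand as free ligand, in complex with one exchanged, or in what that complex decomposes to.

3. Add temperature and time. The north-west readings are flat by 10.0 min, and birch is warmer, so I expect birch to reach its flat stretch in time. Holding the north-west share gives 36.3% for birch.

4. For alder, at 25 °C, I take the south-west run, whose last reading is still rising, at a share of 42.7%. Alder differs from that run in temperature and charge, so this is a rough carry-over, and it gives 32.0%. My reckoning therefore puts birch ahead by 4.3 percentage points.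

The forecast also names birch, but with lower figures than mine, 31% for birch and 25% for alder. Of birch it says: “Its dilute charge raises the ceiling to about 30–36%, while heat lowers it.”

Birch gives 40.0% and alder 33.5%, so birch wins by 6.5 points.

    complex with one exchanged → decomposed reagent (k = 0.0480 min⁻¹, Ea = 80.0 kJ mol⁻¹)
    crystals ⇌ leaving ligand, rate k2*(cs2 - [leaving ligand]) while solid is left; crystals form when [leaving ligand] > cs2 (solubility = 0.0970 M, k = 3.00 min⁻¹)
    leaving ligand + starting complex → side product (k = 0.110 L mol⁻¹ min⁻¹, Ea = 47.0 kJ mol⁻¹)
    complex with one exchanged + incoming ligand → leaving ligand + complex with two exchanged (k = 1.00 L mol⁻¹ min⁻¹, Ea = 47.0 kJ mol⁻¹)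
    starting complex + incoming ligand → leaving ligand + complex with one exchanged (k = 0.580 L mol⁻¹ min⁻¹, Ea = 72.0 kJ mol⁻¹)
    (constants at 25 °C)

At 15.0 min, the ligand share of birch is 53.3%, and decomposed reagent stands at 42.8% of the starting complex charged. A neighbouring flask repeats birch with 0.035 M of starting complex, and there the limiting reagent changes: 0.27% of the starting complex remains. That neighbour reaches 64.2% of its own smaller charge, yet its ligand share is 21.4%, with 73% of the incoming ligand left.

(The data were generated by integration with made-up constants, noise included.)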